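## Analysis of the target

The target is a sesquilignan made of three guaiacyl-type units. Its core is a 1-aryl-2,3-dimethyltetralin: ring A is the fused arene (6-OMe, 7-OH), ring B the carbocycle C1–C4/C4a/C8a, and ring C the aryl group on C1. The C4' oxygen of ring C is etherified by C8' of a 1-(4-hydroxy-3-methoxyphenyl)-1-hydroxypropan-2-yl unit (ring D, carbinol carbon C7'). Ring B carries three contiguous stereocentres, C1 (S), C2 (S) and C3 (R), with aryl, methyl and methyl all trans; the side chain carries C7' (S) and C8' (R) in the erythro relationship, and ring C insulates the two sets, so each must be set in absolute terms. The sensitive functions are the two free phenols, the doubly benzylic C1–H and above all the para-hydroxybenzylic alcohol at C7', which ionises to a quinone methide under acid and is prone to hydrogenolysis. The main difficulty is that C1 is a diarylmethine whose two aryl groups, ring A and ring C, are both 3,4-dioxygenated and differ only in which oxygen bears methyl, so neither a catalyst nor an electrophilic ring closure readily tells them apart; C2 and C3 bear only methyl groups and offer no heteroatom handle. The strategy rests on the pair C1/C2: a diarylmethine next to a methyl-bearing carbon is what results when an aryl group and a methyl group are added across the two alkene carbons of a ring A styrenyl boron compound, with boron left on C2 as the handle for C3 and C4. A chlorine at C4a marks ring A throughout and finally closes ring B at C4–C4a, so the two aryl groups are never equivalent.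

## Retrosynthetic reasoning

Target 33 is traced back to its bis(silyl) ether 32, so that the last step is a mild fluoride desilylation that leaves the C7' carbinol alone. The C7'–H bond of 32 is then cut to give aryl ketone 31. With C8' already in place, chelation-controlled hydride delivery should give the erythro (7'S,8'R) arrangement.

Ketone 31 is cut at the C7'–ring D bond into Weinreb amide 27 and aryl Grignard reagent 30, which comes from bromide 29 and that from bromophenol 28. Amide 27 comes from ester 26, and 26 from phenol 24 and ethyl (S)-lactate 25 by cutting the C8'–O bond. The forward reaction is a Mitsunobu etherification that inverts the lactate centre to the required 8'R configuration. This cut lets a chiral-pool ester supply C8' and keeps the labile carbinol out of the route until the penultimate step.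

Phenol 24 is the debenzylated form of tetralin 23. The ring C oxygen carries the only benzyl ether, so hydrogenolysis unmasks it while ring A stays silylated.

In 23 the C4–C4a bond is cut, giving the open-chain primary alkylboronate 22 with chlorine at the future C4a. The cut is not made at C1–C8a, because an electrophilic closure onto C1 could not distinguish ring A from ring C. A cross-coupling can only occur at the carbon that bears the halogen. The forward reaction is an intramolecular Suzuki–Miyaura coupling.

Boronate 22 is the one-carbon (C4) homologue of secondary boronate 20. Boronate 20 is cut at C2–C3 into secondary boronate 16 and the lithiated benzoate 18 derived from ester 17. Both homologations are 1,2-shifts with retention at the migrating carbon, so C2 is carried over unchanged and C3 is fixed by the configuration of reagent 18 alone.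

Boronate 16 is cut twice, at the bond from C1 to ring C and at C2–CH3, leading back to (Z)-alkenylboronate 9, aryl triflate 13 and methyllithium 14. The forward reaction has to add methyl and aryl anti across the alkene, with methyl going to the boron-bearing carbon, and on one alkene face only. This forms two C–C bonds and both C1 and C2 in one step and keeps boron on C2. Boron in 9 is bound to diol 6, because with less hindered diols the borates of β-substituted alkenylboronates tend to pass the alkenyl group straight to palladium.

Alkenylboronate 9 comes from terminal alkyne 4, catecholborane 7 and diol 6 (from dione 5) by a trans-hydroboration that places boron cis to the aryl group. Alkyne 4 comes from aldehyde 3 by one-carbon homologation, 3 from phenol 2 by silylation, and 2 from aldehyde 1 by selective demethylation. Aldehyde 1 already has chlorine para to the oxygen that becomes the C7 phenol.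

Triflate 13 comes from phenol 12, and 12 from O-benzylvanillin 10 through formate 11 by Baeyer–Villiger oxidation.

## Alternatives that were turned down

Alternative 1: Ring B is closed at C1–C2. Acid dehydrates the diaryl carbinol A2 to the para-quinone methide of ring C, and the enamine formed from the tethered aldehyde and a secondary-amine catalyst attacks C1 through its α-carbon to give aldehyde A1.
- For it: the closure is metal-free and mild; the free ring C phenol it needs is the one later used for the side chain; C2 carries an epimerisable formyl group, so the all-trans isomer can be reached by equilibration.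
- Against it: the formyl group must afterwards be reduced to methyl (about three steps); C1 is set only by induction from C3 through a cyclic transition state; the chiral chain has to be built and placed ortho to the carbinol on ring A; the absolute configuration of three centres rests on one remote methyl centre.
- Comparison: this alternative is stronger in avoiding palladium and three successive boron steps. The chosen route offers instead independent catalyst or reagent control at C1/C2 and at C3, and puts the C2 methyl group in directly.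

Alternative 2: Ring B is cut at C1–C2 and C3–C4. Irradiation of aldehyde A4 gives a hydroxy-ortho-quinodimethane that adds crotonate A5 to give A3.
- For it: two bonds, the ring and four stereocentres form in one step with predictable relative configuration from simple precursors, and the allyl and benzyl ethers already distinguish the phenols.
- Against it: there is no reliable absolute control with a simple crotonate, so a resolution would be needed; C3 arrives as an ester and C4 as a carbinol, which must be taken down to CH3 and CH2 (four to five steps, including a benzylic deoxygenation next to the doubly benzylic C1).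
- Comparison: this alternative is stronger in bond-forming efficiency for the ring. The chosen route builds C3 and C4 at the correct oxidation level and controls the absolute configuration.

Alternative 3: Ring B is cut at C2–C3 and C1–C8a. One-electron oxidation of alkene A7 by a photocatalyst, attack by alkene A8 to form C2–C3, and capture of the C1 cation by ring A give A6.
- For it: this is clearly the shortest way to the core, giving the whole skeleton with the three ring stereocentres trans from two near-commodity alkenes in one step.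
- Against it: the product is racemic, with no element in the step to control absolute configuration; cross- and homo-dimerisation of two alkenes of similar oxidation potential compete, as do cyclobutane dimers; the closing arene is the one deactivated by the ester.
- Comparison: this alternative is far stronger on step economy and equal on relative configuration. The chosen route offers absolute control and unambiguous chemo- and regiocontrol, at the cost of about ten more steps.

Key step: step 8

Remarks on the chemistry:
- "B(mac)" denotes boron bound to both oxygens of cis-diol 6 (a cis-6b,9a-dimethyl-6b,9a-dihydroacenaphtho[1,2-d][1,3,2]dioxaborole, boron at position 8). It is used in place of a pinacol ester because borates of β-substituted alkenyl pinacol boronates mainly undergo direct alkenyl transfer to palladium.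
- Assumption: aldehyde 1 (6-chloroveratraldehyde) is taken as purchasable.

## Route

Step 1
Reactants: 1 2-chloro-4,5-dimethoxybenzaldehyde
Product: 2 2-chloro-5-hydroxy-4-methoxybenzaldehyde
Conditions: DL-methionine, conc. H2SO4, rt
Reagents that add atoms: none
Why: Brønsted-acid ether cleavage with methionine as methyl acceptor; the 4-methoxy oxygen is tied up by conjugation with the protonated formyl group, so only the 5-methoxy group (meta to the aldehyde) is protonated and demethylated, the selectivity known for the 2-bromo analogue.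

Step 2
Reactants: 2 2-chloro-5-hydroxy-4-methoxybenzaldehyde
Product: 3 2-chloro-4-methoxy-5-(triisopropylsilyloxy)benzaldehyde
Conditions: TIPSCl, imidazole, DMF, rt
Reagents that add atoms: triisopropylsilyl chloride, CC(C)[Si](Cl)(C(C)C)C(C)C
Why: Standard silylation of a phenol; the triisopropylsilyl ether withstands the organolithium, Grignard and aqueous-base steps ahead and falls to fluoride at the end.

Step 3
Reactants: 3 2-chloro-4-methoxy-5-(triisopropylsilyloxy)benzaldehyde
Product: 4 1-chloro-2-ethynyl-5-methoxy-4-(triisopropylsilyloxy)benzene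
Conditions: Me3SiCHN2, LiN(iPr)2, THF, −78 °C → rt
Reagents that add atoms: trimethylsilyldiazomethane, C[Si](C)(C)C=[N+]=[N-]
Why: Colvin rearrangement: the lithiated diazo compound adds to the aldehyde, silanolate and N2 are lost and the alkylidene carbene rearranges to the aryl alkyne; the medium is aprotic, so the aryl silyl ether is not exposed to carbonate in methanol.

Step 4
Reactants: 5 acenaphthoquinone (acenaphthylene-1,2-dione)
Product: 6 cis-1,2-dimethyl-1,2-dihydroacenaphthylene-1,2-diol (meso)
Conditions: AlMe3, toluene, 0 °C → rt; aq. Rochelle salt; recrystallisation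
Reagents that add atoms: trimethylaluminium, C[Al](C)C
Why: Double 1,2-addition of methyl to the dione; the second methyl group should enter anti to the bulky aluminium alkoxide on the neighbouring carbon, giving the cis diol, which is the only isomer able to bridge one boron atom.

Step 5
Reactants: 4 1-chloro-2-ethynyl-5-methoxy-4-(triisopropylsilyloxy)benzene; 7 catecholborane; 6 cis-1,2-dimethyl-1,2-dihydroacenaphthylene-1,2-diol
Product: 9 [(Z)-2-(2-chloro-4-methoxy-5-triisopropylsilyloxyphenyl)ethenyl]B(mac), via catechol boronate 8 (not isolated)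
Conditions: 7, [Rh(cod)Cl]2 (cat.), P(iPr)3, Et3N, cyclohexane, rt; then 6, rt
Reagents that add atoms: none
Why: Rhodium-catalysed trans-hydroboration of a terminal alkyne through a rhodium vinylidene, which puts boron on the terminal carbon cis to the aryl group; the labile catechol ester 8 is then exchanged in the same flask for the hindered aliphatic diol 6 (transesterification) to give a stable Z boronate.

Step 6
Reactants: 10 O-benzylvanillin (4-benzyloxy-3-methoxybenzaldehyde)
Product: 12 4-benzyloxy-3-methoxyphenol, via aryl formate 11 (not isolated)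
Conditions: mCPBA, CH2Cl2, rt; then K2CO3, MeOH, 0 °C
Reagents that add atoms: 3-chloroperoxybenzoic acid, OOC(=O)c1cccc(Cl)c1
Why: Baeyer–Villiger (Dakin-type) oxidation of an electron-rich benzaldehyde, in which the aryl group migrates to oxygen, followed by methanolysis of formate 11.

Step 7
Reactants: 12 4-benzyloxy-3-methoxyphenol
Product: 13 4-benzyloxy-3-methoxyphenyl trifluoromethanesulfonate
Conditions: Tf2O, pyridine, CH2Cl2, 0 °C
Reagents that add atoms: trifluoromethanesulfonic anhydride, O=S(=O)(OS(=O)(=O)C(F)(F)F)C(F)(F)F
Why: O-Sulfonylation of a phenol; the triflate is the electrophile that gives the cationic arylpalladium species needed in step 8.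

Step 8
Reactants: 9 [(Z)-2-(2-chloro-4-methoxy-5-triisopropylsilyloxyphenyl)ethenyl]B(mac); 14 methyllithium; 13 4-benzyloxy-3-methoxyphenyl trifluoromethanesulfonate
Product: 16 [(1S,2R)-1-(4-benzyloxy-3-methoxyphenyl)-1-(2-chloro-4-methoxy-5-triisopropylsilyloxyphenyl)propan-2-yl]B(mac), via lithium borate 15 (not isolated)
Conditions: 14 (halide-free, Et2O), THF, 0 °C; then 13, Pd(OAc)2 (cat.), MandyPhos (cat.; the antipode that gives the (1S,2R)-boronate), THF, 60 °C
Reagents that add atoms: none
Why: Proposed new method: the closest known reaction type is the palladium-catalysed enantioselective conjunctive cross-coupling of alkenylboron ate complexes with aryl triflates, which with the hindered diol 6 on boron extends to β-alkyl alkenylboronates, whereas a β-aryl (Z)-alkenyl borate has not been used. Zerovalent palladium formed from Pd(OAc)2 and the bisphosphine inserts into the C–O bond of triflate 13, much faster than into the electron-rich aryl chloride of ring A, and the cationic aryl complex of divalent palladium binds the alkene of borate 15. Methyl then shifts from boron to C2 on the face opposite palladium while palladium bonds to C1, where ring A stabilises the benzylic palladium alkyl, and reductive elimination with retention forms the bond from C1 to ring C. No ring is closed. Because methyl and aryl add anti across a geometrically defined Z alkene, the relative configuration of C1 and C2 is the one that becomes 1,2-trans in ring B, and the ferrocenyl bisphosphine selects the alkene face and so the absolute configuration (1S,2R); the sense of induction on this new alkene class has to be confirmed on the first run. The step needs the metalate shift to win over direct alkenyl transfer to palladium, which the hindered diol on boron secures, and reductive elimination to outrun β-hydride loss from C1–Pd, which the wide-bite-angle ligand favours. Halide-free 14 is used because halide ions block the cationic pathway.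

Step 9
Reactants: 17 ethyl 2,4,6-triisopropylbenzoate; 16 [(1S,2R)-1-(4-benzyloxy-3-methoxyphenyl)-1-(2-chloro-4-methoxy-5-triisopropylsilyloxyphenyl)propan-2-yl]B(mac)
Product: 20 [(2S,3S,4S)-4-(4-benzyloxy-3-methoxyphenyl)-4-(2-chloro-4-methoxy-5-triisopropylsilyloxyphenyl)-3-methylbutan-2-yl]B(mac), via lithiated benzoate 18 (not isolated), via borate complex 19 (not isolated)
Conditions: 17, s-BuLi, (+)-sparteine, Et2O, −78 °C; then 16, −78 °C → 35 °C
Reagents that add atoms: none
Why: Lithiation–borylation: sparteine-mediated enantioselective deprotonation of 17 gives the (R)-configured carbenoid 18, which adds to boron with retention; on warming, C2 migrates in 19 with retention at C2 and inversion at the carbenoid carbon as the benzoate leaves, so C3 is set by the reagent alone. The hindered benzoate is used in place of a carbamate because its borate complexes rearrange without a Lewis acid and do not revert, which matters for a secondary boronate flanked by a diarylmethyl group.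

Step 10
Reactants: 20 [(2S,3S,4S)-4-(4-benzyloxy-3-methoxyphenyl)-4-(2-chloro-4-methoxy-5-triisopropylsilyloxyphenyl)-3-methylbutan-2-yl]B(mac)
Product: 22 [(2R,3S,4S)-4-(4-benzyloxy-3-methoxyphenyl)-4-(2-chloro-4-methoxy-5-triisopropylsilyloxyphenyl)-2,3-dimethylbutyl]B(mac), via chloromethyl borate 21 (not isolated)
Conditions: BrCH2Cl, n-BuLi, THF, −78 °C → rt
Reagents that add atoms: bromochloromethane, ClCBr
Why: Matteson homologation: (chloromethyl)lithium formed in situ by bromine–lithium exchange adds to boron, and in 21 the C3 alkyl group migrates with retention and loss of chloride, inserting C4; exchange of n-BuLi with BrCH2Cl is faster than attack on the aryl chloride.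

Step 11
Reactants: 22 [(2R,3S,4S)-4-(4-benzyloxy-3-methoxyphenyl)-4-(2-chloro-4-methoxy-5-triisopropylsilyloxyphenyl)-2,3-dimethylbutyl]B(mac)
Product: 23 (1S,2S,3R)-1-(4-benzyloxy-3-methoxyphenyl)-6-methoxy-2,3-dimethyl-7-(triisopropylsilyloxy)-1,2,3,4-tetrahydronaphthalene
Conditions: Pd(OAc)2 (cat.), RuPhos, K3PO4, toluene/H2O, 90 °C
Reagents that add atoms: none
Why: Intramolecular B-alkyl Suzuki–Miyaura coupling: zerovalent palladium with the bulky biarylphosphine inserts into the electron-rich aryl chloride, the primary alkyl group is transferred from boron with the help of hydroxide, and reductive elimination closes ring B at C4–C4a through a seven-membered palladacycle; no stereocentre is touched, and since only ring A carries halogen, ring C cannot take part.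

Step 12
Reactants: 23 (1S,2S,3R)-1-(4-benzyloxy-3-methoxyphenyl)-6-methoxy-2,3-dimethyl-7-(triisopropylsilyloxy)-1,2,3,4-tetrahydronaphthalene
Product: 24 2-methoxy-4-[(1S,2S,3R)-6-methoxy-2,3-dimethyl-7-(triisopropylsilyloxy)-1,2,3,4-tetrahydronaphthalen-1-yl]phenol
Conditions: H2 (1 atm), Pd/C, EtOAc/EtOH, rt
Reagents that add atoms: none
Why: Hydrogenolysis of the only benzyl ether; the silyl ether, the methyl ethers and the tetralin are inert, and the aryl chloride is already gone.

Step 13
Reactants: 24 2-methoxy-4-[(1S,2S,3R)-6-methoxy-2,3-dimethyl-7-(triisopropylsilyloxy)-1,2,3,4-tetrahydronaphthalen-1-yl]phenol; 25 ethyl (S)-lactate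
Product: 26 ethyl (2R)-2-{2-methoxy-4-[(1S,2S,3R)-6-methoxy-2,3-dimethyl-7-(triisopropylsilyloxy)-1,2,3,4-tetrahydronaphthalen-1-yl]phenoxy}propanoate
Conditions: PPh3, DIAD, THF, 0 °C → rt
Reagents that add atoms: none
Why: Mitsunobu etherification: the phenol displaces the activated secondary hydroxyl of the lactate by SN2 with inversion, which turns the (S)-lactate centre into the (R)-configured C8'.

Step 14
Reactants: 26 ethyl (2R)-2-{2-methoxy-4-[(1S,2S,3R)-6-methoxy-2,3-dimethyl-7-(triisopropylsilyloxy)-1,2,3,4-tetrahydronaphthalen-1-yl]phenoxy}propanoate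
Product: 27 (2R)-N-methoxy-N-methyl-2-{2-methoxy-4-[(1S,2S,3R)-6-methoxy-2,3-dimethyl-7-(triisopropylsilyloxy)-1,2,3,4-tetrahydronaphthalen-1-yl]phenoxy}propanamide
Conditions: MeNHOMe·HCl, iPrMgCl, THF, −20 °C
Reagents that add atoms: N,O-dimethylhydroxylamine hydrochloride, CNOC.Cl
Why: Weinreb amide formation by aminolysis of the ester with the magnesium amide at low temperature; under these conditions α-alkoxy stereocentres of lactate derivatives are normally retained.

Step 15
Reactants: 28 4-bromo-2-methoxyphenol
Product: 29 (4-bromo-2-methoxyphenoxy)triisopropylsilane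
Conditions: TIPSCl, imidazole, DMF, rt
Reagents that add atoms: triisopropylsilyl chloride, CC(C)[Si](Cl)(C(C)C)C(C)C
Why: Silylation of the phenol, so that ring D carries the same fluoride-labile group as ring A.

Step 16
Reactants: 29 (4-bromo-2-methoxyphenoxy)triisopropylsilane; 27 (2R)-N-methoxy-N-methyl-2-{2-methoxy-4-[(1S,2S,3R)-6-methoxy-2,3-dimethyl-7-(triisopropylsilyloxy)-1,2,3,4-tetrahydronaphthalen-1-yl]phenoxy}propanamide
Product: 31 (2R)-1-[3-methoxy-4-(triisopropylsilyloxy)phenyl]-2-{2-methoxy-4-[(1S,2S,3R)-6-methoxy-2,3-dimethyl-7-(triisopropylsilyloxy)-1,2,3,4-tetrahydronaphthalen-1-yl]phenoxy}propan-1-one, via aryl Grignard reagent 30 (not isolated)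
Conditions: 29, Mg, THF, 45 °C; then 27, THF, −10 °C; aq. NH4Cl
Reagents that add atoms: none
Why: Weinreb ketone synthesis: Grignard reagent 30 adds once to amide 27 and the chelated tetrahedral intermediate collapses only on quench, so neither over-addition nor base-induced epimerisation at C8' of the ketone is expected.

Step 17
Reactants: 31 (2R)-1-[3-methoxy-4-(triisopropylsilyloxy)phenyl]-2-{2-methoxy-4-[(1S,2S,3R)-6-methoxy-2,3-dimethyl-7-(triisopropylsilyloxy)-1,2,3,4-tetrahydronaphthalen-1-yl]phenoxy}propan-1-one
Product: 32 (1S,2R)-1-[3-methoxy-4-(triisopropylsilyloxy)phenyl]-2-{2-methoxy-4-[(1S,2S,3R)-6-methoxy-2,3-dimethyl-7-(triisopropylsilyloxy)-1,2,3,4-tetrahydronaphthalen-1-yl]phenoxy}propan-1-ol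
Conditions: Zn(BH4)2, Et2O, −30 °C; aq. NH4Cl
Reagents that add atoms: none
Why: Chelation-controlled reduction (Cram chelate model): zinc bridges the carbonyl oxygen and the α-aryloxy oxygen, helped by the ortho-methoxy group, and hydride attacks the carbonyl face on the side of the C8' hydrogen, which gives the 7'S carbinol, erythro to the 8'R ether carbon.

Step 18
Reactants: 32 (1S,2R)-1-[3-methoxy-4-(triisopropylsilyloxy)phenyl]-2-{2-methoxy-4-[(1S,2S,3R)-6-methoxy-2,3-dimethyl-7-(triisopropylsilyloxy)-1,2,3,4-tetrahydronaphthalen-1-yl]phenoxy}propan-1-ol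
Product: 33 4-[(1S,2R)-1-hydroxy-2-{4-[(1S,2S,3R)-7-hydroxy-6-methoxy-2,3-dimethyl-1,2,3,4-tetrahydronaphthalen-1-yl]-2-methoxyphenoxy}propyl]-2-methoxyphenol (CID53359464)
Conditions: Bu4NF, AcOH, THF, 0 °C
Reagents that add atoms: none
Why: Fluoride cleavage of both aryl silyl ethers; acetic acid buffers the phenoxides so that the para-hydroxybenzylic alcohol is not driven towards a quinone methide.

## Compound list

1 | 2-chloro-4,5-dimethoxybenzaldehyde | COc1cc(Cl)c(C=O)cc1OC | starting material
2 | 2-chloro-5-hydroxy-4-methoxybenzaldehyde | COc1cc(Cl)c(C=O)cc1O | intermediate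
3 | 2-chloro-4-methoxy-5-(triisopropylsilyloxy)benzaldehyde | COc1cc(Cl)c(C=O)cc1O[Si](C(C)C)(C(C)C)C(C)C | intermediate
4 | 1-chloro-2-ethynyl-5-methoxy-4-(triisopropylsilyloxy)benzene | COc1cc(Cl)c(C#C)cc1O[Si](C(C)C)(C(C)C)C(C)C | intermediate
5 | acenaphthoquinone (acenaphthylene-1,2-dione) | O=C1C(=O)c2cccc3cccc1c23 | starting material
6 | cis-1,2-dimethyl-1,2-dihydroacenaphthylene-1,2-diol | C[C@]1(O)c2cccc3cccc(c23)[C@@]1(C)O | intermediate
7 | catecholborane (1,3,2-benzodioxaborole) | B1Oc2ccccc2O1 | starting material
8 | 2-[(Z)-2-(2-chloro-4-methoxy-5-triisopropylsilyloxyphenyl)ethenyl]-1,3,2-benzodioxaborole | COc1cc(Cl)c(/C=C\B2Oc3ccccc3O2)cc1O[Si](C(C)C)(C(C)C)C(C)C | intermediate (not isolated)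
9 | [(Z)-2-(2-chloro-4-methoxy-5-triisopropylsilyloxyphenyl)ethenyl]B(mac) | COc1cc(Cl)c(/C=C\B2O[C@@]3(C)c4cccc5cccc(c45)[C@@]3(C)O2)cc1O[Si](C(C)C)(C(C)C)C(C)C | intermediate
10 | O-benzylvanillin (4-benzyloxy-3-methoxybenzaldehyde) | COc1cc(C=O)ccc1OCc1ccccc1 | starting material
11 | 4-benzyloxy-3-methoxyphenyl formate | COc1cc(OC=O)ccc1OCc1ccccc1 | intermediate (not isolated)
12 | 4-benzyloxy-3-methoxyphenol | COc1cc(O)ccc1OCc1ccccc1 | intermediate
13 | 4-benzyloxy-3-methoxyphenyl trifluoromethanesulfonate | COc1cc(OS(=O)(=O)C(F)(F)F)ccc1OCc1ccccc1 | intermediate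
14 | methyllithium | [Li]C | starting material
15 | lithium methyl borate of 9 (ate complex, boron configuration undefined) | [Li+].C[B-]1(/C=C\c2cc(O[Si](C(C)C)(C(C)C)C(C)C)c(OC)cc2Cl)O[C@@]2(C)c3cccc4cccc(c34)[C@@]2(C)O1 | intermediate (not isolated)
16 | [(1S,2R)-1-(4-benzyloxy-3-methoxyphenyl)-1-(2-chloro-4-methoxy-5-triisopropylsilyloxyphenyl)propan-2-yl]B(mac) | COc1cc([C@H]([C@@H](C)B2O[C@@]3(C)c4cccc5cccc(c45)[C@@]3(C)O2)c2cc(O[Si](C(C)C)(C(C)C)C(C)C)c(OC)cc2Cl)ccc1OCc1ccccc1 | intermediate
17 | ethyl 2,4,6-triisopropylbenzoate | CCOC(=O)c1c(C(C)C)cc(C(C)C)cc1C(C)C | starting material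
18 | (R)-1-lithioethyl 2,4,6-triisopropylbenzoate (sparteine complex) | [Li][C@H](C)OC(=O)c1c(C(C)C)cc(C(C)C)cc1C(C)C | intermediate (not isolated)
19 | lithium borate complex of 16 and 18 | [Li+].COc1cc([C@H]([C@@H](C)[B-]2([C@H](C)OC(=O)c3c(C(C)C)cc(C(C)C)cc3C(C)C)O[C@@]3(C)c4cccc5cccc(c45)[C@@]3(C)O2)c2cc(O[Si](C(C)C)(C(C)C)C(C)C)c(OC)cc2Cl)ccc1OCc1ccccc1 | intermediate (not isolated)
20 | [(2S,3S,4S)-4-(4-benzyloxy-3-methoxyphenyl)-4-(2-chloro-4-methoxy-5-triisopropylsilyloxyphenyl)-3-methylbutan-2-yl]B(mac) | COc1cc([C@H]([C@@H](C)[C@H](C)B2O[C@@]3(C)c4cccc5cccc(c45)[C@@]3(C)O2)c2cc(O[Si](C(C)C)(C(C)C)C(C)C)c(OC)cc2Cl)ccc1OCc1ccccc1 | intermediate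
21 | lithium (chloromethyl)borate of 20 | [Li+].COc1cc([C@H]([C@@H](C)[C@H](C)[B-]2(CCl)O[C@@]3(C)c4cccc5cccc(c45)[C@@]3(C)O2)c2cc(O[Si](C(C)C)(C(C)C)C(C)C)c(OC)cc2Cl)ccc1OCc1ccccc1 | intermediate (not isolated)
22 | [(2R,3S,4S)-4-(4-benzyloxy-3-methoxyphenyl)-4-(2-chloro-4-methoxy-5-triisopropylsilyloxyphenyl)-2,3-dimethylbutyl]B(mac) | COc1cc([C@H]([C@@H](C)[C@H](C)CB2O[C@@]3(C)c4cccc5cccc(c45)[C@@]3(C)O2)c2cc(O[Si](C(C)C)(C(C)C)C(C)C)c(OC)cc2Cl)ccc1OCc1ccccc1 | intermediate
23 | (1S,2S,3R)-1-(4-benzyloxy-3-methoxyphenyl)-6-methoxy-2,3-dimethyl-7-(triisopropylsilyloxy)-1,2,3,4-tetrahydronaphthalene | COc1cc([C@H]2c3cc(O[Si](C(C)C)(C(C)C)C(C)C)c(OC)cc3C[C@@H](C)[C@@H]2C)ccc1OCc1ccccc1 | intermediate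
24 | 2-methoxy-4-[(1S,2S,3R)-6-methoxy-2,3-dimethyl-7-(triisopropylsilyloxy)-1,2,3,4-tetrahydronaphthalen-1-yl]phenol | COc1cc([C@H]2c3cc(O[Si](C(C)C)(C(C)C)C(C)C)c(OC)cc3C[C@@H](C)[C@@H]2C)ccc1O | intermediate
25 | ethyl (S)-lactate | CCOC(=O)[C@H](C)O | starting material
26 | ethyl (2R)-2-{2-methoxy-4-[(1S,2S,3R)-6-methoxy-2,3-dimethyl-7-(triisopropylsilyloxy)-1,2,3,4-tetrahydronaphthalen-1-yl]phenoxy}propanoate | CCOC(=O)[C@@H](C)Oc1ccc([C@H]2c3cc(O[Si](C(C)C)(C(C)C)C(C)C)c(OC)cc3C[C@@H](C)[C@@H]2C)cc1OC | intermediate
27 | (2R)-N-methoxy-N-methyl-2-{2-methoxy-4-[(1S,2S,3R)-6-methoxy-2,3-dimethyl-7-(triisopropylsilyloxy)-1,2,3,4-tetrahydronaphthalen-1-yl]phenoxy}propanamide | CON(C)C(=O)[C@@H](C)Oc1ccc([C@H]2c3cc(O[Si](C(C)C)(C(C)C)C(C)C)c(OC)cc3C[C@@H](C)[C@@H]2C)cc1OC | intermediate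
28 | 4-bromo-2-methoxyphenol | COc1cc(Br)ccc1O | starting material
29 | (4-bromo-2-methoxyphenoxy)triisopropylsilane | COc1cc(Br)ccc1O[Si](C(C)C)(C(C)C)C(C)C | intermediate
30 | [3-methoxy-4-(triisopropylsilyloxy)phenyl]magnesium bromide | COc1cc([Mg]Br)ccc1O[Si](C(C)C)(C(C)C)C(C)C | intermediate (not isolated)
31 | (2R)-1-[3-methoxy-4-(triisopropylsilyloxy)phenyl]-2-{2-methoxy-4-[(1S,2S,3R)-6-methoxy-2,3-dimethyl-7-(triisopropylsilyloxy)-1,2,3,4-tetrahydronaphthalen-1-yl]phenoxy}propan-1-one | COc1cc(C(=O)[C@@H](C)Oc2ccc([C@H]3c4cc(O[Si](C(C)C)(C(C)C)C(C)C)c(OC)cc4C[C@@H](C)[C@@H]3C)cc2OC)ccc1O[Si](C(C)C)(C(C)C)C(C)C | intermediate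
32 | (1S,2R)-1-[3-methoxy-4-(triisopropylsilyloxy)phenyl]-2-{2-methoxy-4-[(1S,2S,3R)-6-methoxy-2,3-dimethyl-7-(triisopropylsilyloxy)-1,2,3,4-tetrahydronaphthalen-1-yl]phenoxy}propan-1-ol | COc1cc([C@H](O)[C@@H](C)Oc2ccc([C@H]3c4cc(O[Si](C(C)C)(C(C)C)C(C)C)c(OC)cc4C[C@@H](C)[C@@H]3C)cc2OC)ccc1O[Si](C(C)C)(C(C)C)C(C)C | intermediate
33 | 4-[(1S,2R)-1-hydroxy-2-{4-[(1S,2S,3R)-7-hydroxy-6-methoxy-2,3-dimethyl-1,2,3,4-tetrahydronaphthalen-1-yl]-2-methoxyphenoxy}propyl]-2-methoxyphenol | COc1cc([C@H](O)[C@@H](C)Oc2ccc([C@H]3c4cc(O)c(OC)cc4C[C@@H](C)[C@@H]3C)cc2OC)ccc1O | target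

## Step count and least certain steps

Total step count: 18. Longest linear sequence: 14 steps (1, 2, 3, 5, 8, 9, 10, 11, 12, 13, 14, 16, 17, 18).

**Step 8 (key step, proposed new method).** Three processes are most likely to go wrong.
- Direct transfer of the alkenyl group from boron to palladium may occur without methyl migration, because a β-substituent slows the metalate shift and the ortho-chloroaryl group crowds the alkene.
- β-Hydride loss from the benzylic palladium intermediate may compete with reductive elimination.
- Face selection may be incomplete, or the Z geometry may erode before the shift, which would give the 1,2-cis series.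

Fallback with known chemistry, setting out from aldehyde 3: Wittig olefination with ethyltriphenylphosphonium bromide and KN(SiMe3)2 gives 1-chloro-5-methoxy-2-[(Z)-prop-1-enyl]-4-(triisopropylsilyloxy)benzene F1. Copper/palladium-catalysed arylboration of F1 with bis(pinacolato)diboron and 1-(benzyloxy)-4-bromo-2-methoxybenzene F2 follows (CuCl with a chiral N-heterocyclic carbene, Pd(OAc)2/RuPhos, NaOtBu, ambient temperature, so that the ring A chloride is not touched). Boron and aryl add to the same face: syn borylcupration is followed by stereoretentive transfer to palladium. From the Z alkene this gives the pinacol ester 2-[(1S,2R)-1-(4-benzyloxy-3-methoxyphenyl)-1-(2-chloro-4-methoxy-5-triisopropylsilyloxyphenyl)propan-2-yl]-4,4,5,5-tetramethyl-1,3,2-dioxaborolane F3. F3 is taken through the homologations of steps 9 and 10 to the pinacol esters F4 (the secondary boronate corresponding to 20) and F5 (the primary boronate corresponding to 22). F5 is cyclised as in step 11, which brings the sequence back to the route at 23.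

**Step 9.** Formation of the borate complex at a secondary boron centre flanked by a diarylmethyl group and a hindered diol may be slow or reversible. The carbenoid 18 would then decompose before it is captured and 16 would be recovered.

**Step 11.** Transfer of the primary alkyl group from the hindered diol ester to palladium may be slow. Protodechlorination or β-hydride loss could then take over, and hot aqueous base may start to cleave the aryl silyl ether.

Fallback, setting out from 22:
- Oxidation with NaBO3·4H2O gives the primary alcohol F6 (CH2OH in place of CH2B(mac), configuration unchanged).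
- I2, PPh3 and imidazole give the primary iodide F7.
- Zinc dust with LiCl gives the alkylzinc iodide F8.
- Intramolecular Negishi coupling with the aryl chloride (Pd(OAc)2/CPhos, THF) returns to the route at 23.

**Step 5.** Z selectivity in the trans-hydroboration of an ortho-substituted aryl alkyne may be incomplete, and rhodium may dimerise the alkyne. Any E isomer would end as the 1,2-cis diastereomer after step 8.

Fallback, setting out from 4: deprotonation with n-BuLi, addition of B(OiPr)3 and treatment with HCl in Et2O give the diisopropyl alkynylboronate F9. Exchange with diol 6 in the same flask gives the alkynyl B(mac) ester F10. Syn-hydrozirconation with Cp2Zr(H)Cl followed by protonolysis with water gives the Z alkenylboronate, which comes back to the route at 9.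

**Step 17.** Chelation by the weakly basic aryloxy oxygen may be incomplete, which would lower the erythro preference. Any epimerisation of the α-aryloxy ketone before reduction would add further isomers.

Fallback, setting out from 31: if the reduction gives mainly the threo (1R,2R) alcohol F11, F11 is inverted at C7' by a Mitsunobu reaction with 4-nitrobenzoic acid (PPh3, DIAD) to the (1S,2R) 4-nitrobenzoate F12. Methanolysis (K2CO3, MeOH, 0 °C) returns to the route at 32. A silyl ether lost at this point is of no consequence, since step 18 removes both.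

## Further compounds

F1 | step 8 | 1-chloro-5-methoxy-2-[(Z)-prop-1-enyl]-4-(triisopropylsilyloxy)benzene | COc1cc(Cl)c(/C=C\C)cc1O[Si](C(C)C)(C(C)C)C(C)C
F2 | step 8 | 1-(benzyloxy)-4-bromo-2-methoxybenzene | COc1cc(Br)ccc1OCc1ccccc1
F3 | step 8 | 2-[(1S,2R)-1-(4-benzyloxy-3-methoxyphenyl)-1-(2-chloro-4-methoxy-5-triisopropylsilyloxyphenyl)propan-2-yl]-4,4,5,5-tetramethyl-1,3,2-dioxaborolane | COc1cc([C@H]([C@@H](C)B2OC(C)(C)C(C)(C)O2)c2cc(O[Si](C(C)C)(C(C)C)C(C)C)c(OC)cc2Cl)ccc1OCc1ccccc1
F4 | step 8 | 2-[(2S,3S,4S)-4-(4-benzyloxy-3-methoxyphenyl)-4-(2-chloro-4-methoxy-5-triisopropylsilyloxyphenyl)-3-methylbutan-2-yl]-4,4,5,5-tetramethyl-1,3,2-dioxaborolane | COc1cc([C@H]([C@@H](C)[C@H](C)B2OC(C)(C)C(C)(C)O2)c2cc(O[Si](C(C)C)(C(C)C)C(C)C)c(OC)cc2Cl)ccc1OCc1ccccc1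
F5 | step 8 | 2-[(2R,3S,4S)-4-(4-benzyloxy-3-methoxyphenyl)-4-(2-chloro-4-methoxy-5-triisopropylsilyloxyphenyl)-2,3-dimethylbutyl]-4,4,5,5-tetramethyl-1,3,2-dioxaborolane | COc1cc([C@H]([C@@H](C)[C@H](C)CB2OC(C)(C)C(C)(C)O2)c2cc(O[Si](C(C)C)(C(C)C)C(C)C)c(OC)cc2Cl)ccc1OCc1ccccc1
F6 | step 11 | 4-(4-benzyloxy-3-methoxyphenyl)-4-(2-chloro-4-methoxy-5-triisopropylsilyloxyphenyl)-2,3-dimethylbutan-1-ol (configuration as in 22) | COc1cc([C@H]([C@@H](C)[C@H](C)CO)c2cc(O[Si](C(C)C)(C(C)C)C(C)C)c(OC)cc2Cl)ccc1OCc1ccccc1
F7 | step 11 | primary iodide corresponding to F6 (CH2I in place of CH2OH) | COc1cc([C@H]([C@@H](C)[C@H](C)CI)c2cc(O[Si](C(C)C)(C(C)C)C(C)C)c(OC)cc2Cl)ccc1OCc1ccccc1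
F8 | step 11 | alkylzinc iodide corresponding to F7 (CH2ZnI in place of CH2I) | COc1cc([C@H]([C@@H](C)[C@H](C)C[Zn]I)c2cc(O[Si](C(C)C)(C(C)C)C(C)C)c(OC)cc2Cl)ccc1OCc1ccccc1
F9 | step 5 | diisopropyl [(2-chloro-4-methoxy-5-triisopropylsilyloxyphenyl)ethynyl]boronate | COc1cc(Cl)c(C#CB(OC(C)C)OC(C)C)cc1O[Si](C(C)C)(C(C)C)C(C)C
F10 | step 5 | [(2-chloro-4-methoxy-5-triisopropylsilyloxyphenyl)ethynyl]B(mac) | COc1cc(Cl)c(C#CB2O[C@@]3(C)c4cccc5cccc(c45)[C@@]3(C)O2)cc1O[Si](C(C)C)(C(C)C)C(C)C
F11 | step 17 | (1R,2R) epimer of 32 (threo alcohol) | COc1cc([C@@H](O)[C@@H](C)Oc2ccc([C@H]3c4cc(O[Si](C(C)C)(C(C)C)C(C)C)c(OC)cc4C[C@@H](C)[C@@H]3C)cc2OC)ccc1O[Si](C(C)C)(C(C)C)C(C)C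
F12 | step 17 | 4-nitrobenzoate of 32 (1S,2R) | COc1cc([C@H](OC(=O)c2ccc([N+](=O)[O-])cc2)[C@@H](C)Oc2ccc([C@H]3c4cc(O[Si](C(C)C)(C(C)C)C(C)C)c(OC)cc4C[C@@H](C)[C@@H]3C)cc2OC)ccc1O[Si](C(C)C)(C(C)C)C(C)C
A1 | alternative 1 | 7-benzyloxy-1-(4-hydroxy-3-methoxyphenyl)-6-methoxy-3-methyl-1,2,3,4-tetrahydronaphthalene-2-carbaldehyde (all-trans, ring centres arranged as in the target) | COc1cc([C@H]2c3cc(OCc4ccccc4)c(OC)cc3C[C@@H](C)[C@@H]2C=O)ccc1O
A2 | alternative 1 | (3R)-4-{4-benzyloxy-2-[hydroxy(4-hydroxy-3-methoxyphenyl)methyl]-5-methoxyphenyl}-3-methylbutanal | COc1cc(C(O)c2cc(OCc3ccccc3)c(OC)cc2C[C@@H](C)CC=O)ccc1O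
A3 | alternative 2 | methyl 1-(4-allyloxy-3-methoxyphenyl)-7-benzyloxy-4-hydroxy-6-methoxy-2-methyl-1,2,3,4-tetrahydronaphthalene-3-carboxylate (C1, C2, C3 all-trans, 4-OH cis to the ester) | COc1cc([C@H]2c3cc(OCc4ccccc4)c(OC)cc3[C@@H](O)[C@@H](C(=O)OC)[C@@H]2C)ccc1OCC=C
A4 | alternative 2 | 2-(4-allyloxy-3-methoxybenzyl)-4-benzyloxy-5-methoxybenzaldehyde | COc1cc(Cc2cc(OCc3ccccc3)c(OC)cc2C=O)ccc1OCC=C
A5 | alternative 2 | methyl (E)-but-2-enoate | C/C=C/C(=O)OC
A6 | alternative 3 | (1S,2S,3R)-1-(4-benzyloxy-3-methoxyphenyl)-6-methoxy-2,3-dimethyl-1,2,3,4-tetrahydronaphthalen-7-yl pivalate | COc1cc([C@H]2c3cc(OC(=O)C(C)(C)C)c(OC)cc3C[C@@H](C)[C@@H]2C)ccc1OCc1ccccc1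
A7 | alternative 3 | 1-benzyloxy-2-methoxy-4-[(E)-prop-1-enyl]benzene | C/C=C/c1ccc(OCc2ccccc2)c(OC)c1
A8 | alternative 3 | 2-methoxy-4-[(E)-prop-1-enyl]phenyl pivalate | C/C=C/c1ccc(OC(=O)C(C)(C)C)c(OC)c1
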